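**Plan**
1. Ring numbering: O1, C2, C3 (carbinol arm), C4 (benzyl arm), C5. C5 is a CH2 between O1 and C4, and C4 carries an ArCH2 group, so the first cut (after deprotection) is C4–C5: an O1–CH2 radical adding to a styrene.
2. The opened chain is an alkoxyacetic acid. Further cuts: O1–C5 (ether from a primary alcohol and bromoacetic acid), C3–carbinol carbon (aldol of a 4-arylbut-3-enoyl imide with protected syringaldehyde), and the styrene C=C (Wittig).
3. Forward: one benzyl-protected syringaldehyde is used twice. The chain is built linearly (Wittig, acylation, aldol, silylation, reduction, O-alkylation), the only ring closes in the radical step, and two deprotections finish.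
4. Stereochemistry: the carbinol centre (S) and C3 (R) come from an Evans syn aldol on (S)-4-benzyl-2-oxazolidinone; C4 (R), trans to C3, comes from the chair-like 5-exo transition state.
5. Protecting groups: phenols as benzyl ethers (inert to NaH and to radicals, unlike aryl silyl ethers); the carbinol as a triisopropylsilyl ether (should not migrate to the primary alkoxide).

Key step: step 8

Remark: the target SMILES is read as (3R,4R) in the ring with an (S) carbinol, which means trans ring substituents and a syn-aldol relationship between C3 and the carbinol carbon.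

**Step 1**
Reactants: 1 syringaldehyde (4-hydroxy-3,5-dimethoxybenzaldehyde)
Product: 2 4-(benzyloxy)-3,5-dimethoxybenzaldehyde
Conditions: BnBr, K2CO3, DMF, 60 °C
Reagents that add atoms: benzyl bromide, BrCc1ccccc1
Why: Williamson O-benzylation of the acidic para-formyl phenol; the benzyl ether is chosen because it is inert to the alkoxide, hydride and radical conditions ahead and leaves by hydrogenolysis once the alkene is gone.

**Step 2**
Reactants: 2 4-(benzyloxy)-3,5-dimethoxybenzaldehyde; 3 (2-carboxyethyl)triphenylphosphonium bromide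
Product: 5 (E)-4-[4-(benzyloxy)-3,5-dimethoxyphenyl]but-3-enoic acid, via carboxylate ylide 4 (not isolated)
Conditions: NaN(SiMe3)2 (2.2 equiv), THF, −78 °C to rt; then 1 M HCl; recrystallisation
Reagents that add atoms: none
Why: Wittig olefination with the carboxylate-bearing ylide, which with aromatic aldehydes should give the styrylacetic acid mainly as the E isomer (conjugation with the arene keeps the double bond in the β,γ position), and the alkene geometry is in any case erased later when this carbon becomes the benzyl CH2.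

**Step 3**
Reactants: 5 (E)-4-[4-(benzyloxy)-3,5-dimethoxyphenyl]but-3-enoic acid; 6 (S)-4-benzyl-2-oxazolidinone
Product: 8 (S)-4-benzyl-3-{(E)-4-[4-(benzyloxy)-3,5-dimethoxyphenyl]but-3-enoyl}oxazolidin-2-one, via mixed pivalic anhydride 7 (not isolated)
Conditions: PivCl, Et3N, THF, −20 °C; then 6, LiCl, −20 °C to rt
Reagents that add atoms: none
Why: N-acylation of the oxazolidinone through the mixed pivalic anhydride under the Et3N/LiCl protocol, which avoids strong base and so should leave the styrene double bond in place.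

**Step 4**
Reactants: 8 (S)-4-benzyl-3-{(E)-4-[4-(benzyloxy)-3,5-dimethoxyphenyl]but-3-enoyl}oxazolidin-2-one; 2 4-(benzyloxy)-3,5-dimethoxybenzaldehyde
Product: 11 (4S)-4-benzyl-3-[(2S,3E)-4-[4-(benzyloxy)-3,5-dimethoxyphenyl]-2-{(S)-[4-(benzyloxy)-3,5-dimethoxyphenyl](hydroxy)methyl}but-3-enoyl]oxazolidin-2-one, via Z-dibutylboron dienolate 9 (not isolated), via dibutylboron aldolate 10 (not isolated)
Conditions: Bu2BOTf, iPr2NEt, CH2Cl2, −78 to 0 °C; then 2, −78 to 0 °C; then pH 7 buffer, MeOH, 30% H2O2, 0 °C
Reagents that add atoms: none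
Why: Evans syn aldol, in which soft enolisation gives the Z-boron dienolate that reacts at its α-carbon through a closed chair-like six-membered transition state on the face opposite the benzyl group of the auxiliary, setting C2 (S) and the carbinol carbon (S) of the acyl chain, which become C3 (R, a change of descriptor only) and the carbinol (S) of the target.

**Step 5**
Reactants: 11 the syn-aldol adduct
Product: 12 (4S)-4-benzyl-3-[(2S,3E)-4-[4-(benzyloxy)-3,5-dimethoxyphenyl]-2-{(S)-[4-(benzyloxy)-3,5-dimethoxyphenyl][(triisopropylsilyl)oxy]methyl}but-3-enoyl]oxazolidin-2-one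
Conditions: TIPSOTf, 2,6-lutidine, CH2Cl2, 0 °C to rt
Reagents that add atoms: triisopropylsilyl trifluoromethanesulfonate, CC(C)[Si](C(C)C)(C(C)C)OS(=O)(=O)C(F)(F)F
Why: Silylation with a silyl triflate and a hindered base blocks retro-aldol cleavage, and triisopropylsilyl is chosen over smaller silyl groups because it should not migrate to the neighbouring primary alkoxide in step 7.

**Step 6**
Reactants: 12 the silylated imide
Product: 13 (2R,3E)-4-[4-(benzyloxy)-3,5-dimethoxyphenyl]-2-{(S)-[4-(benzyloxy)-3,5-dimethoxyphenyl][(triisopropylsilyl)oxy]methyl}but-3-en-1-ol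
Conditions: LiBH4, MeOH (1.1 equiv), Et2O, 0 °C; then 1 M NaOH
Reagents that add atoms: none
Why: Reductive removal of the auxiliary, in which LiBH4 attacks the exocyclic imide carbonyl and should give the primary alcohol without touching the styrene, the silyl ether or the α-stereocentre, the oxazolidinone being recovered.

**Step 7**
Reactants: 13 the primary alcohol; 14 bromoacetic acid
Product: 15 2-{[(2R,3E)-4-[4-(benzyloxy)-3,5-dimethoxyphenyl]-2-{(S)-[4-(benzyloxy)-3,5-dimethoxyphenyl][(triisopropylsilyl)oxy]methyl}but-3-en-1-yl]oxy}acetic acid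
Conditions: NaH (4 equiv), Bu4NI (cat.), THF, 0 to 45 °C; then 1 M HCl to pH 3, 0 °C
Reagents that add atoms: none
Why: Williamson ether synthesis between the sodium alkoxide and sodium bromoacetate should give the alkoxyacetic acid directly, the benzyl and triisopropylsilyl ethers being inert to NaH.

**Step 8**
Reactants: 15 the alkoxyacetic acid
Product: 17 (3R,4R)-3-{(S)-[4-(benzyloxy)-3,5-dimethoxyphenyl][(triisopropylsilyl)oxy]methyl}-4-[4-(benzyloxy)-3,5-dimethoxybenzyl]tetrahydrofuran, via Barton ester 16 (not isolated)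
Conditions: N-hydroxypyridine-2-thione, DCC, CH2Cl2, dark, 0 °C to rt; then slow addition to t-BuSH (10 equiv), PhMe, visible light (tungsten lamp), 0 °C
Reagents that add atoms: none
Why: Barton decarboxylation, in which the thiohydroxamate ester fragments under visible light in a radical chain and loses CO2 to give the nucleophilic O1–CH2 radical (C5). This radical adds 5-exo-trig to the styrene carbon next to C3, which forms C4–C5 and closes the tetrahydrofuran, and the benzylic radical so formed takes hydrogen from t-BuSH while the thiyl radical carries the chain by attacking the thiocarbonyl group of the next ester. The closest known reaction type is the 5-exo cyclisation of alkoxymethyl radicals onto alkenes to give 3,4-disubstituted tetrahydrofurans. The new stereocentre C4 is controlled by C3: in the chair-like transition state the bulky silyloxybenzyl group at C3 sits pseudo-equatorial, which places the future benzyl arm trans to it and gives (4R). The step needs ring closure before hydrogen transfer and trans over cis; the first is secured by the styrene acceptor (fast closure to a stabilised benzylic radical) together with a tertiary thiol and slow addition of the ester, the second by the size of the C3 substituent and the low temperature.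

**Step 9**
Reactants: 17 the protected tetrahydrofuran
Product: 18 (3R,4R)-3-{(S)-(4-hydroxy-3,5-dimethoxyphenyl)[(triisopropylsilyl)oxy]methyl}-4-(4-hydroxy-3,5-dimethoxybenzyl)tetrahydrofuran
Conditions: H2 (1 atm), 10% Pd/C, EtOAc, rt
Reagents that add atoms: none
Why: Catalytic hydrogenolysis of the two aryl benzyl ethers, with no alkene left and the bulky silyl ether expected to keep the one benzylic C–O bond of the skeleton from hydrogenolysis.

**Step 10**
Reactants: 18 the bis-phenol silyl ether
Product: 19 (3R,4R)-3-[(S)-hydroxy(4-hydroxy-3,5-dimethoxyphenyl)methyl]-4-(4-hydroxy-3,5-dimethoxybenzyl)tetrahydrofuran (CNP0257794.1)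
Conditions: Bu4NF, AcOH (1:1), THF, 0 °C to rt
Reagents that add atoms: none
Why: Fluoride-mediated desilylation under buffered, non-acidic conditions, chosen because acid would ionise the electron-rich benzylic carbinol and invite Friedel–Crafts closure onto the other arene, so the (S) centre should be left untouched.

**Compound list**
1 | syringaldehyde | COc1cc(C=O)cc(OC)c1O | starting material
2 | 4-(benzyloxy)-3,5-dimethoxybenzaldehyde | COc1cc(C=O)cc(OC)c1OCc1ccccc1 | intermediate
3 | (2-carboxyethyl)triphenylphosphonium bromide | OC(=O)CC[P+](c1ccccc1)(c1ccccc1)c1ccccc1.[Br-] | starting material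
4 | sodium 3-(triphenylphosphoranylidene)propanoate, the carboxylate ylide (not isolated) | [Na+].[O-]C(=O)CC=P(c1ccccc1)(c1ccccc1)c1ccccc1 | intermediate
5 | (E)-4-[4-(benzyloxy)-3,5-dimethoxyphenyl]but-3-enoic acid | COc1cc(/C=C/CC(=O)O)cc(OC)c1OCc1ccccc1 | intermediate
6 | (S)-4-benzyl-2-oxazolidinone | O=C1N[C@@H](Cc2ccccc2)CO1 | starting material
7 | (E)-4-[4-(benzyloxy)-3,5-dimethoxyphenyl]but-3-enoic pivalic anhydride (not isolated) | COc1cc(/C=C/CC(=O)OC(=O)C(C)(C)C)cc(OC)c1OCc1ccccc1 | intermediate
8 | (S)-4-benzyl-3-{(E)-4-[4-(benzyloxy)-3,5-dimethoxyphenyl]but-3-enoyl}oxazolidin-2-one | COc1cc(/C=C/CC(=O)N2[C@@H](Cc3ccccc3)COC2=O)cc(OC)c1OCc1ccccc1 | intermediate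
9 | Z-dibutylboron dienolate of imide 8 (not isolated) | COc1cc(/C=C/C=C(\OB(CCCC)CCCC)N2[C@@H](Cc3ccccc3)COC2=O)cc(OC)c1OCc1ccccc1 | intermediate
10 | dibutylboron aldolate of 11 (not isolated) | COc1cc(/C=C/[C@H](C(=O)N2[C@@H](Cc3ccccc3)COC2=O)[C@H](OB(CCCC)CCCC)c2cc(OC)c(OCc3ccccc3)c(OC)c2)cc(OC)c1OCc1ccccc1 | intermediate
11 | (4S)-4-benzyl-3-[(2S,3E)-4-[4-(benzyloxy)-3,5-dimethoxyphenyl]-2-{(S)-[4-(benzyloxy)-3,5-dimethoxyphenyl](hydroxy)methyl}but-3-enoyl]oxazolidin-2-one | COc1cc(/C=C/[C@H](C(=O)N2[C@@H](Cc3ccccc3)COC2=O)[C@H](O)c2cc(OC)c(OCc3ccccc3)c(OC)c2)cc(OC)c1OCc1ccccc1 | intermediate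
12 | triisopropylsilyl ether of 11 | COc1cc(/C=C/[C@H](C(=O)N2[C@@H](Cc3ccccc3)COC2=O)[C@H](O[Si](C(C)C)(C(C)C)C(C)C)c2cc(OC)c(OCc3ccccc3)c(OC)c2)cc(OC)c1OCc1ccccc1 | intermediate
13 | (2R,3E)-4-[4-(benzyloxy)-3,5-dimethoxyphenyl]-2-{(S)-[4-(benzyloxy)-3,5-dimethoxyphenyl][(triisopropylsilyl)oxy]methyl}but-3-en-1-ol | COc1cc(/C=C/[C@H](CO)[C@H](O[Si](C(C)C)(C(C)C)C(C)C)c2cc(OC)c(OCc3ccccc3)c(OC)c2)cc(OC)c1OCc1ccccc1 | intermediate
14 | bromoacetic acid | OC(=O)CBr | starting material
15 | 2-{[(2R,3E)-4-[4-(benzyloxy)-3,5-dimethoxyphenyl]-2-{(S)-[4-(benzyloxy)-3,5-dimethoxyphenyl][(triisopropylsilyl)oxy]methyl}but-3-en-1-yl]oxy}acetic acid | COc1cc(/C=C/[C@H](COCC(=O)O)[C@H](O[Si](C(C)C)(C(C)C)C(C)C)c2cc(OC)c(OCc3ccccc3)c(OC)c2)cc(OC)c1OCc1ccccc1 | intermediate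
16 | 2-thioxopyridin-1(2H)-yl ester of acid 15, the Barton ester (not isolated) | COc1cc(/C=C/[C@H](COCC(=O)ON2C=CC=CC2=S)[C@H](O[Si](C(C)C)(C(C)C)C(C)C)c2cc(OC)c(OCc3ccccc3)c(OC)c2)cc(OC)c1OCc1ccccc1 | intermediate
17 | (3R,4R)-3-{(S)-[4-(benzyloxy)-3,5-dimethoxyphenyl][(triisopropylsilyl)oxy]methyl}-4-[4-(benzyloxy)-3,5-dimethoxybenzyl]tetrahydrofuran | COc1cc(C[C@H]2COC[C@@H]2[C@H](O[Si](C(C)C)(C(C)C)C(C)C)c2cc(OC)c(OCc3ccccc3)c(OC)c2)cc(OC)c1OCc1ccccc1 | intermediate
18 | (3R,4R)-3-{(S)-(4-hydroxy-3,5-dimethoxyphenyl)[(triisopropylsilyl)oxy]methyl}-4-(4-hydroxy-3,5-dimethoxybenzyl)tetrahydrofuran | COc1cc(C[C@H]2COC[C@@H]2[C@H](O[Si](C(C)C)(C(C)C)C(C)C)c2cc(OC)c(O)c(OC)c2)cc(OC)c1O | intermediate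
19 | (3R,4R)-3-[(S)-hydroxy(4-hydroxy-3,5-dimethoxyphenyl)methyl]-4-(4-hydroxy-3,5-dimethoxybenzyl)tetrahydrofuran | COc1cc(C[C@H]2COC[C@@H]2[C@H](O)c2cc(OC)c(O)c(OC)c2)cc(OC)c1O | target

**Step count and risks**
Total steps: 10. Longest linear sequence: 10 steps, from syringaldehyde 1 to target 19; aldehyde 2 enters twice, in steps 2 and 4.

Most likely to fail:

Step 8. Three processes could erode the key step:
- hydrogen transfer to the O–CH2 radical before ring closure;
- transfer of the 2-pyridylthio group to the benzylic radical in place of hydrogen, or reversible thiyl addition to the styrene;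
- insufficient preference for the trans ring.

The fallback keeps the same radical and the same bond but changes how the radical is made. It sets out from acid 15 and returns at 17. Acid 15 would be coupled with N-hydroxyphthalimide (N,N'-diisopropylcarbodiimide, cat. DMAP, CH2Cl2, rt) to give the isolable N-hydroxyphthalimide ester F1. Blue-light irradiation of F1 with Ru(bpy)3(PF6)2 (1 mol%), Hantzsch ester and iPr2NEt in CH2Cl2 at rt should reduce the ester by single-electron transfer. Loss of phthalimide anion and CO2 then gives the same O1–CH2 radical, which closes 5-exo; the benzylic radical is quenched by hydrogen transfer from the Hantzsch ester, so no thiyl radical and no thiocarbonyl group are present.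

Step 7. The alkylation of a β-branched alkoxide by an anionic electrophile may be slow, and on long exposure to NaH silyl transfer from the secondary oxygen to the primary alkoxide could begin. The fallback avoids any alkoxide. It sets out from alcohol 13 and returns at 15. Slow addition of ethyl diazoacetate to 13 and Rh2(OAc)4 (1 mol%) in CH2Cl2 at rt should give, by O–H insertion of the rhodium carbenoid under neutral conditions, the ethyl alkoxyacetate F2. The trans-disubstituted styrene is a poor cyclopropanation partner by comparison. Saponification with LiOH in THF/H2O at rt then gives 15, with the benzyl and triisopropylsilyl ethers unaffected.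

Step 2. The β-carboxylate ylide can fragment to acrylate and Ph3P before it olefinates, and E/Z control may be incomplete. The fallback builds the same acid by metathesis. It sets out from aldehyde 2 and returns at 5. Methylenation of 2 with Ph3P=CH2 (Ph3PCH3Br, KOtBu, THF, 0 °C) gives 2-(benzyloxy)-5-ethenyl-1,3-dimethoxybenzene F3. Cross-metathesis of F3 with but-3-enoic acid (3 equiv) using the second-generation Hoveyda–Grubbs catalyst, (H2IMes)Cl2Ru=CH(C6H4-2-OiPr), in CH2Cl2 at 40 °C should give acid 5 as the thermodynamically favoured E isomer.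

**Further compounds**
F1 | step 8 | 1,3-dioxoisoindolin-2-yl ester of acid 15 | COc1cc(/C=C/[C@H](COCC(=O)ON2C(=O)c3ccccc3C2=O)[C@H](O[Si](C(C)C)(C(C)C)C(C)C)c2cc(OC)c(OCc3ccccc3)c(OC)c2)cc(OC)c1OCc1ccccc1
F2 | step 7 | ethyl ester of acid 15 | COc1cc(/C=C/[C@H](COCC(=O)OCC)[C@H](O[Si](C(C)C)(C(C)C)C(C)C)c2cc(OC)c(OCc3ccccc3)c(OC)c2)cc(OC)c1OCc1ccccc1
F3 | step 2 | 2-(benzyloxy)-5-ethenyl-1,3-dimethoxybenzene | COc1cc(C=C)cc(OC)c1OCc1ccccc1
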